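## Structural features

The target is a bichalcone: two (E)-1-(2-hydroxyaryl)-3-(4-hydroxyphenyl)prop-2-en-1-one units whose ketone-bearing rings are joined through one diaryl ether oxygen. Ring A is 1,2,4,5-tetrasubstituted (enoyl at C1, OH at C2, OMe at C4, ether oxygen at C5). Ring B is 1,2,4-trisubstituted (enoyl at C1', OH at C2', ether oxygen at C4'), so the ether links C5 to C4'. There is no stereocentre; the only stereochemical elements are the two trans enone double bonds, which are the thermodynamically preferred isomers. The fragile parts are the two 2'-hydroxychalcone units, which are Michael acceptors and can close to flavanones under forcing acid or base, and the electron-rich ring A, a masked methoxyhydroquinone that is easily oxidised. The real difficulty is the unsymmetrical diaryl ether between two electron-rich, differently oxygenated rings, together with placing each acyl group ortho to the correct hydroxyl. The key step uses the fact that on ring B the oxygens at C2' and C4' are meta to each other with C3'–H between them: a four-carbon vinylketene (C2', C5', C6', C1') and an aryloxyacetylene (C3', C4') assemble exactly this pattern, so the ether oxygen arrives as the phenol oxygen of ring A and no aryl–oxygen bond has to be made by coupling. The hydroxyls at C2 and C2' afterwards direct the acyl groups to C1 and C1', which are also para to the methoxy and aryloxy oxygens.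

## Logic of the disconnections

28 to 27. Only the two acetal O–CH2 bonds on the outer phenolic oxygens are restored. Free outer phenols would sit as phenoxides in the base-mediated condensation and deactivate the aldehyde partner. The forward cleavage must be mild enough not to cyclise the 2'-hydroxy enones.

27 to 24 and two equivalents of 25. Both Cα=Cβ bonds are cut, the aldol retron of an aryl enone. This removes both C6–C1 units at once and leaves a bis(methyl ketone). The forward step must run twice on one molecule in the presence of two free ortho hydroxyls, and the trans geometry must result from dehydration under thermodynamic control.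

24 to 20 and two equivalents of 21. The aryl–carbonyl bonds C1–C(=O) and C1'–C(=O) are cut and each acetyl group is traced back to the oxygen of its own ring (Fries retron). Each new bond lies ortho to a hydroxyl and para to an ether oxygen, the most nucleophilic and chelation-assisted positions. This leaves a diaryl ether diol without carbon substituents, and one molecule of 21 is consumed per ring. The forward step must distinguish C1' from C5' and C3' on ring B. Transferring the complete cinnamoyl arms instead is treated under Alternative 1.

20 to 19. The O–CH2 bond at O2 is restored, because this oxygen must stay masked while the other oxygen of ring A is carried through base, organolithium and heat. The forward step is a simple acid methanolysis, done before any Lewis acid is applied.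

19 to 14 and 11. In ring B the bonds C1'–C2', C2'–C3' and C4'–C5' are cut. Ring B disappears completely and the diaryl ether C–O bond becomes the alkynyl C–O bond already present in 11. The forward step is a thermal cascade whose (2+2) event must follow the polarity of the two partners, so that OH and OAr end up meta.

11 to 8. The triple bond is traced back to a 1,2-dichloroalkene by formal addition of HCl and Cl. The forward step needs two equivalents of organolithium at low temperature without metalation of the ring.

8 to 5 and 6. The O–C(sp2) bond is cut. The two alkyne carbons then come from a cheap C2 chloroalkene and a phenol, with no metal-catalysed O-alkynylation. The forward step needs only carbonate base.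

5 to 4 to 3. These are protecting-group interchanges: benzyl on the oxygen next to OMe, the acetal on the other. They keep the two hydroquinone oxygens distinguishable at every stage. The benzyl group must be removable without acid.

3 to 1. The aryl C–O bond is traced back to an aryl C–CHO bond (peracid oxidation retron). The two ring oxygens thereby originate from different functional groups and cannot be confused. The forward step requires aryl migration to beat hydride migration, which the para benzyloxy group ensures.

14 to 13 to 12. The C=C bond is traced to a β-bromo ketone (elimination of HBr) and the C–Br bond to a C–CO2H bond (bromodecarboxylation). The demand is practical: 14 is volatile and polymerisable and must be handled cold in solution.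

## Other disconnections considered

Alternative 1: The cut is made at the two aryl–carbonyl bonds C1–C(=O) and C1'–C(=O) of the bis(methanesulfonate) A1. It leads back to the diaryl ether bis-cinnamate A2, in which both 4-(mesyloxy)cinnamoyl groups sit on O2 and O2'. In the forward direction TiCl4 or AlCl3 would ionise each ester and the acyl group would re-enter its own ring ortho to the liberated phenoxide (double Fries rearrangement). No ring is closed.
- In favour: each C6–C3 arm arrives complete with its E double bond. The phenol oxygens serve first as attachment points and then as ortho directors. A2 would be available by one acylation of diol 20 with acid chloride A3, so this alternative concerns only the endgame and is compatible with the benzannulation.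
- Against: a cinnamate on an electron-rich ring under a strong Lewis acid can also undergo conjugate hydroarylation to a 4-aryl-dihydrocoumarin. The 2'-hydroxychalcone products can close to flavanones in the same medium. Ring B can take the acyl group para to oxygen (C5') instead of at C1'. AlCl3 threatens the methyl ether. The mesylates must finally be removed by base or nucleophile from a base-sensitive bis-enone.
- Comparison: the structural reasoning is the same as in the chosen plan, which also moves an acyl group from O2 and O2' to C1 and C1'. From 20 the number of steps is equal (three each). Convergence is better, since only one C–C bond-forming operation follows ring construction. The total count is worse because A3 must be prepared. Mechanistically it is weaker, because the migrating group is itself an acid-sensitive acceptor, whereas the acetyl group of step 10 has no second reaction channel. It does not say how the diaryl ether is made, so it cannot replace step 8.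

Alternative 2: Ring B is cut at C5'–C6' and C1'–C2'. This gives the 1,1-dioxygenated 3-aryloxy diene A5, whose aryloxy group is O5 of a complete ring A chalcone, and the cross-conjugated enynone A6 (one alkene, one terminal alkyne). In the forward direction a (4+2) cycloaddition joins the nucleophilic CH2 terminus of A5 to the alkyne terminus of A6 and the ketene acetal carbon to the acyl-bearing alkyne carbon. Loss of methanol and desilylation would then give the tris-MOM ether A4 with C2'–OH free.
- In favour: the regiochemistry follows from matched polarity. The acyl group of ring B arrives already at C1', so no later acylation of ring B is needed; on this point the alternative is better than the chosen plan, which leaves C1' as C–H. Like the chosen plan it avoids any aryl–oxygen coupling, and here the two are equal.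
- Against: A5 requires γ-deprotonation and O-silylation (LiN(i-Pr)2, Me3SiCl) of a β-aryloxy enoate that already carries a chalcone enone. The enoate itself needs an oxa-Michael addition of a hindered ortho-methoxy phenol. A5 is hydrolytically labile. A6 is a doubly activated acceptor that can polymerise or react at its alkene.
- Comparison: one cycloaddition plus elimination is mechanistically simpler than four consecutive pericyclic events. However, the ring is built on advanced, sensitive material, whereas step 8 works on two small fragments. The linear sequence would not be expected to be shorter than the ten steps of the chosen plan, and it carries three acetal groups through the ring construction.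

Alternative 3: The two phenolic C–O bonds C2–O and C2'–O of bis(2-hydroxyacetophenone) A7 are cut. A7 is the same compound as 24, and the cut gives the bis-acetophenone diaryl ether A8. In the forward direction [RuCl2(p-cymene)]2 (a divalent ruthenium precatalyst) with K2S2O8 in CF3CO2H and (CF3CO)2O would cyclometalate each ring ortho to its acetyl group and oxidise the C–Ru bond to C–O. The aryl trifluoroacetates formed would be hydrolysed on work-up.
- In favour: A8 would come from one SNAr reaction of phenol A9 with fluoroarene A10, so A7 would be reached in two steps with no protecting group. In step economy this is clearly better than the chosen plan, which needs ten steps to reach 24. The endgame from A7 is identical, so the two are equal there. On ring A the C2–H bond is less hindered than C6–H, which is flanked by the aryloxy group. On ring B the two ortho positions are equivalent.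
- Against: two directed oxidations must both go to completion on one molecule while each ring stops after one hydroxylation. Ring B has a second, equivalent ortho C–H bond. Ring A is an electron-rich anisole in a persulfate/trifluoroacetic medium that can also oxidise arenes without direction or attack aryl methyl ketones in a Baeyer–Villiger sense. The ketone is a weak directing group, and any loss of selectivity would give isomers that are hard to separate.
- Comparison: here the oxygenation pattern depends on site-by-site chelation control, whereas in the chosen plan it is fixed by how ring B is constructed. If the hydroxylation were as selective as hoped, this would be the shorter and better route. The chosen plan trades about eight extra steps for an oxygenation pattern that cannot come out wrong.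

Key step: step 8

Remark on the chemistry: 1 (the benzyl ether of vanillin), 21 and 25 are taken as catalogue compounds; 1 and 25 would otherwise each cost one routine O-alkylation.

## Route

Step 1
Reactants: 1 4-(benzyloxy)-3-methoxybenzaldehyde
Product: 3 4-(benzyloxy)-3-methoxyphenol, via 4-(benzyloxy)-3-methoxyphenyl formate 2 (not isolated)
Conditions: mCPBA, CH2Cl2, 0 °C to rt; then K2CO3, MeOH, rt
Reagents that add atoms: 3-chloroperoxybenzoic acid (mCPBA), O=C(OO)c1cccc(Cl)c1
Why: Baeyer–Villiger oxidation, the peracid form of the Dakin reaction: the para benzyloxy group makes the aryl group migrate in preference to hydride, giving formate 2, which carbonate in methanol transesterifies to phenol 3. Alkaline H2O2 would be unreliable here because the ring carries no free ortho or para hydroxyl.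

Step 2
Reactants: 3 4-(benzyloxy)-3-methoxyphenol
Product: 4 1-(benzyloxy)-2-methoxy-4-(methoxymethoxy)benzene
Conditions: MOMCl, i-Pr2NEt, CH2Cl2, 0 °C to rt
Reagents that add atoms: chloromethyl methyl ether (MOMCl), COCCl
Why: O-alkylation of the phenol by the reactive α-chloro ether under amine base. The MOM acetal is chosen because it withstands carbonate in DMF, n-BuLi at low temperature and the thermal key step.

Step 3
Reactants: 4 1-(benzyloxy)-2-methoxy-4-(methoxymethoxy)benzene
Product: 5 2-methoxy-4-(methoxymethoxy)phenol
Conditions: H2 (1 atm), Pd/C, EtOAc, rt
Reagents that add atoms: none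
Why: Catalytic hydrogenolysis of the benzyl ether under neutral conditions leaves the acid-labile acetal and the methyl ether untouched and frees only the hydroxyl next to the methoxy group.

Step 4
Reactants: 5 2-methoxy-4-(methoxymethoxy)phenol; 6 trichloroethylene
Product: 8 1-{[(E)-1,2-dichloroethenyl]oxy}-2-methoxy-4-(methoxymethoxy)benzene, via dichloroacetylene 7 (not isolated)
Conditions: K2CO3, DMF, 70 °C
Reagents that add atoms: none
Why: Carbonate dehydrochlorinates 6 to dichloroacetylene 7, to which the phenoxide adds in anti fashion to give the (E)-1,2-dichlorovinyl ether, the standard entry to ynol ethers from hydroxyl compounds. Because 7 is toxic and shock-sensitive it is only generated and consumed in dilute solution under inert gas.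

Step 5
Reactants: 8 1-{[(E)-1,2-dichloroethenyl]oxy}-2-methoxy-4-(methoxymethoxy)benzene
Product: 11 1-(ethynyloxy)-2-methoxy-4-(methoxymethoxy)benzene, via chloroethynyl aryl ether 9 (not isolated), via lithium aryloxyacetylide 10 (not isolated)
Conditions: n-BuLi (2.3 equiv), Et2O, −78 to −40 °C; then MeOH, −78 °C
Reagents that add atoms: none
Why: The first equivalent of n-BuLi eliminates HCl to chloroalkyne 9, the second effects chlorine–lithium exchange to acetylide 10, and methanol protonates it (dichlorovinyl ether route to terminal ynol ethers). At −78 °C these events should outrun ring lithiation next to the methoxy and acetal groups; the product is kept cold in solution and used promptly.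

Step 6
Reactants: 12 3-oxocyclobutanecarboxylic acid
Product: 13 3-bromocyclobutanone
Conditions: HgO, Br2, MgSO4, CH2Cl2, reflux
Reagents that add atoms: bromine, BrBr
Why: Cristol–Firth modification of the Hunsdiecker reaction: the acyl hypobromite formed through the mercury carboxylate loses CO2 in a radical chain and the cyclobutyl radical abstracts bromine. The ketone is inert under these conditions; the mercury residues require the handling and disposal appropriate to toxic heavy-metal salts.

Step 7
Reactants: 13 3-bromocyclobutanone
Product: 14 cyclobut-2-en-1-one
Conditions: n-Bu3N, neat, rt; vacuum transfer into a −78 °C trap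
Reagents that add atoms: none
Why: E1cB-type β-elimination of HBr from the β-bromo ketone by the hindered amine. The volatile enone is separated from the ammonium salt by vacuum transfer and stored cold in solution to suppress polymerisation.

Step 8
Reactants: 14 cyclobut-2-en-1-one; 11 1-(ethynyloxy)-2-methoxy-4-(methoxymethoxy)benzene
Product: 19 3-[2-methoxy-4-(methoxymethoxy)phenoxy]phenol, via vinylketene 15 (not isolated), via 4-vinylcyclobutenone adduct 16 (not isolated), via dienylketene 17 (not isolated), via cyclohexadienone 18 (not isolated)
Conditions: 14 (2 equiv), toluene, sealed tube, 80 °C then 110 °C; then KOH, MeOH, rt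
Reagents that add atoms: none
Why: Danheiser benzannulation, a cascade of four pericyclic steps whose closest precedents are the reactions of cyclobutenones with alkoxyacetylenes, silyloxyacetylenes and ynamides. On heating, 14 opens reversibly (4π electrocyclic) to vinylketene 15, which is trapped by the electron-rich alkyne of 11 in a (2+2) cycloaddition: the unsubstituted, nucleophilic alkyne carbon bonds to the ketene carbonyl carbon (C2'–C3') and the oxygen-bearing carbon to the ketene α-carbon (C4'–C5'), giving 16 with the vinyl group on its sp3 carbon. At the higher temperature 16 opens (4π) to dienylketene 17, in which the ketene and vinyl termini are cis, and ring B is closed by a thermal disrotatory 6π electrocyclisation that joins the ketene carbon to the terminal CH2 (C1'–C2'); dienone 18 then tautomerises to phenol 19. No stereocentre remains, since the one in 16 is destroyed on ring opening. The selectivity needed is regiochemical, hydroxyl meta to the aryloxy group with C3'–H between them, and it is secured by the polarisation of the ynol ether (the oxygen donor makes the CH terminus nucleophilic) against the electrophilic ketene carbon. An aryl ynol ether has no C–H bond β to oxygen on the aryl side and so cannot fragment by the retro-ene path that destroys alkyl ynol ethers at these temperatures; the acetal, the methyl ether and the diaryl ether of the product are thermally inert. Excess 14 offsets ketene dimerisation, and the KOH/MeOH treatment cleaves any ester formed when 15 acylates the product phenol.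

Step 9
Reactants: 19 3-[2-methoxy-4-(methoxymethoxy)phenoxy]phenol
Product: 20 3-(4-hydroxy-2-methoxyphenoxy)phenol
Conditions: HCl (cat.), MeOH, 50 °C
Reagents that add atoms: none
Why: Acid-catalysed acetal exchange with methanol removes the MOM group as dimethoxymethane, so no formaldehyde equivalent is present when the electron-rich rings later meet a Lewis acid. The aryl methyl ether and the diaryl ether are stable to these conditions.

Step 10
Reactants: 20 3-(4-hydroxy-2-methoxyphenoxy)phenol; 21 acetic anhydride
Product: 24 1-[5-(4-acetyl-3-hydroxyphenoxy)-2-hydroxy-4-methoxyphenyl]ethanone, via diacetate 22 (not isolated), via bis-BF2 chelate 23 (not isolated)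
Conditions: 21 (2.5 equiv), BF3·OEt2, 0 °C to 90 °C; then H2O/MeOH, 60 °C
Reagents that add atoms: none
Why: One-pot O-acetylation and boron trifluoride-mediated Fries rearrangement, a standard preparation of 2-hydroxyacetophenones from oxygenated phenols: one molecule of 21 per hydroxyl first gives diacetate 22, and BF3 then moves each acetyl group to the ring carbon ortho to its own oxygen, the ortho-hydroxy ketone being held as BF2 chelate 23 until hydrolytic work-up. On ring A the position para to O2 is blocked by the aryloxy group and C3 is flanked, so the acetyl group should go to C1 (para to OMe); on ring B chelation and the para aryloxy oxygen favour C1' over C5' and the flanked C3'. Each acetyl group deactivates its own ring against a second acylation.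

Step 11
Reactants: 24 1-[5-(4-acetyl-3-hydroxyphenoxy)-2-hydroxy-4-methoxyphenyl]ethanone; 25 4-(methoxymethoxy)benzaldehyde
Product: 27 (2E)-1-[2-hydroxy-5-{3-hydroxy-4-[(2E)-3-[4-(methoxymethoxy)phenyl]prop-2-enoyl]phenoxy}-4-methoxyphenyl]-3-[4-(methoxymethoxy)phenyl]prop-2-en-1-one, via bis-aldol adduct 26 (not isolated)
Conditions: 25 (2.4 equiv), KOH (50% aq.), EtOH, rt
Reagents that add atoms: none
Why: Double Claisen–Schmidt condensation: each methyl ketone enolate adds to the non-enolisable aldehyde and aldol 26 dehydrates by an E1cB pathway to the conjugated, thermodynamically preferred E enone, erasing the carbinol stereocentres. The acetal keeps the aldehyde electrophilic (a free 4-phenoxide would not be), and the 2-hydroxyl groups are tolerated as phenoxides.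

Step 12
Reactants: 27 the bis-MOM ether from step 11
Product: 28 (2E)-1-[2-hydroxy-5-{3-hydroxy-4-[(2E)-3-(4-hydroxyphenyl)prop-2-enoyl]phenoxy}-4-methoxyphenyl]-3-(4-hydroxyphenyl)prop-2-en-1-one (the target)
Conditions: HCl (3 M aq.), MeOH, 40 °C
Reagents that add atoms: none
Why: Acid-catalysed acetal methanolysis frees the two outer phenols under conditions commonly used for MOM-protected 2'-hydroxychalcones. Moderate temperature and a short reaction time should keep the hydrogen-bonded 2'-hydroxy enones from closing to flavanones, and the E geometry is not affected.

## Compound list

1 | 4-(benzyloxy)-3-methoxybenzaldehyde | COc1cc(C=O)ccc1OCc1ccccc1 | starting material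
2 | 4-(benzyloxy)-3-methoxyphenyl formate (step 1, not isolated) | COc1cc(OC=O)ccc1OCc1ccccc1 | intermediate
3 | 4-(benzyloxy)-3-methoxyphenol | COc1cc(O)ccc1OCc1ccccc1 | intermediate
4 | 1-(benzyloxy)-2-methoxy-4-(methoxymethoxy)benzene | COCOc1ccc(OCc2ccccc2)c(OC)c1 | intermediate
5 | 2-methoxy-4-(methoxymethoxy)phenol | COCOc1ccc(O)c(OC)c1 | intermediate
6 | trichloroethylene | ClC=C(Cl)Cl | starting material
7 | dichloroacetylene (step 4, not isolated) | ClC#CCl | intermediate
8 | 1-{[(E)-1,2-dichloroethenyl]oxy}-2-methoxy-4-(methoxymethoxy)benzene | Cl/C=C(/Cl)Oc1ccc(OCOC)cc1OC | intermediate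
9 | 1-[(chloroethynyl)oxy]-2-methoxy-4-(methoxymethoxy)benzene (step 5, not isolated) | ClC#COc1ccc(OCOC)cc1OC | intermediate
10 | lithium [2-methoxy-4-(methoxymethoxy)phenoxy]acetylide (step 5, not isolated) | [Li]C#COc1ccc(OCOC)cc1OC | intermediate
11 | 1-(ethynyloxy)-2-methoxy-4-(methoxymethoxy)benzene | C#COc1ccc(OCOC)cc1OC | intermediate
12 | 3-oxocyclobutanecarboxylic acid | O=C1CC(C(=O)O)C1 | starting material
13 | 3-bromocyclobutanone | O=C1CC(Br)C1 | intermediate
14 | cyclobut-2-en-1-one | O=C1C=CC1 | intermediate
15 | buta-1,3-dien-1-one, vinylketene (step 8, not isolated) | C=CC=C=O | intermediate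
16 | 4-ethenyl-3-[2-methoxy-4-(methoxymethoxy)phenoxy]cyclobut-2-en-1-one, racemic (step 8, not isolated) | C=CC1C(=O)C=C1Oc1ccc(OCOC)cc1OC | intermediate
17 | (3E)-3-[2-methoxy-4-(methoxymethoxy)phenoxy]hexa-1,3,5-trien-1-one (step 8, not isolated) | O=C=C/C(Oc1ccc(OCOC)cc1OC)=C\C=C | intermediate
18 | 3-[2-methoxy-4-(methoxymethoxy)phenoxy]cyclohexa-2,4-dien-1-one (step 8, not isolated) | O=C1CC=CC(Oc2ccc(OCOC)cc2OC)=C1 | intermediate
19 | 3-[2-methoxy-4-(methoxymethoxy)phenoxy]phenol | COCOc1ccc(Oc2cccc(O)c2)c(OC)c1 | intermediate
20 | 3-(4-hydroxy-2-methoxyphenoxy)phenol | COc1cc(O)ccc1Oc1cccc(O)c1 | intermediate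
21 | acetic anhydride | CC(=O)OC(C)=O | starting material
22 | 3-[4-(acetyloxy)-2-methoxyphenoxy]phenyl acetate (step 10, not isolated) | COc1cc(OC(C)=O)ccc1Oc1cccc(OC(C)=O)c1 | intermediate
23 | bis(difluoroboron) chelate of 24, each 2-hydroxyacetophenone unit bound through phenolate and carbonyl oxygen in a six-membered O–B–O ring (step 10, not isolated) | COc1cc2O[B-](F)(F)[O+]=C(C)c2cc1Oc1ccc2C(C)=[O+][B-](F)(F)Oc2c1 | intermediate
24 | 1-[5-(4-acetyl-3-hydroxyphenoxy)-2-hydroxy-4-methoxyphenyl]ethanone | COc1cc(O)c(C(C)=O)cc1Oc1ccc(C(C)=O)c(O)c1 | intermediate
25 | 4-(methoxymethoxy)benzaldehyde | COCOc1ccc(C=O)cc1 | starting material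
26 | 3-hydroxy-1-[2-hydroxy-5-{3-hydroxy-4-[3-hydroxy-3-[4-(methoxymethoxy)phenyl]propanoyl]phenoxy}-4-methoxyphenyl]-3-[4-(methoxymethoxy)phenyl]propan-1-one, mixture of diastereomers (step 11, not isolated) | COc1cc(O)c(C(=O)CC(O)c2ccc(OCOC)cc2)cc1Oc1ccc(C(=O)CC(O)c2ccc(OCOC)cc2)c(O)c1 | intermediate
27 | (2E)-1-[2-hydroxy-5-{3-hydroxy-4-[(2E)-3-[4-(methoxymethoxy)phenyl]prop-2-enoyl]phenoxy}-4-methoxyphenyl]-3-[4-(methoxymethoxy)phenyl]prop-2-en-1-one | COc1cc(O)c(C(=O)/C=C/c2ccc(OCOC)cc2)cc1Oc1ccc(C(=O)/C=C/c2ccc(OCOC)cc2)c(O)c1 | intermediate
28 | (2E)-1-[2-hydroxy-5-{3-hydroxy-4-[(2E)-3-(4-hydroxyphenyl)prop-2-enoyl]phenoxy}-4-methoxyphenyl]-3-(4-hydroxyphenyl)prop-2-en-1-one | COc1cc(O)c(C(=O)/C=C/c2ccc(O)cc2)cc1Oc1ccc(C(=O)/C=C/c2ccc(O)cc2)c(O)c1 | target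

## Step count and least certain steps

Total step count: 12. Longest linear sequence: 10 steps (steps 1 to 5 and 8 to 12, from 1); steps 6 and 7 form the two-step side branch to 14.

Step 8 (key step). The most likely failure is loss of both partners to self-reaction before they meet. The terminal aryloxyacetylene can oligomerise at the temperature needed to open 14, and the vinylketene and the strained enone can dimerise or polymerise. An aryloxy alkyne is also a weaker nucleophile than the alkoxy and silyloxy alkynes normally used, so the bimolecular (2+2) event is slower. Incomplete opening of 16 at too low a temperature is a second risk. Fallback, from 5 and returning at 19: copper-catalysed Ullmann-type etherification of 5 with commercial 1-(benzyloxy)-3-bromobenzene (CuI, picolinic acid, K3PO4, DMSO, 90 °C) should give 1-[3-(benzyloxy)phenoxy]-2-methoxy-4-(methoxymethoxy)benzene F1. Neutral hydrogenolysis (H2, Pd/C, EtOAc) would then remove the benzyl group and deliver 19. This forms the aryl–oxygen bond by coupling instead of building ring B.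

Step 5. Two processes threaten it: competing lithiation of the ring ortho to the methoxy or acetal oxygen, and decomposition of the terminal ynol ether on concentration or storage, since terminal aryloxyacetylenes polymerise readily. Fallback, from 8 and returning at 20: the same n-BuLi treatment, but acetylide 10 is quenched with Me3SiCl, which should give {[2-methoxy-4-(methoxymethoxy)phenoxy]ethynyl}(trimethyl)silane F2, a carbon-capped ynol ether that can be purified and stored. Heating F2 with 14 would place silicon at C3' and give 3-[2-methoxy-4-(methoxymethoxy)phenoxy]-2-(trimethylsilyl)phenol F3. The HCl/MeOH conditions of step 9 would then remove the acetal and, by ipso protonation at the carbon flanked by two oxygen donors, the silyl group, rejoining the route at 20.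

Step 10. The main risk is migration of the ring B acetyl group to the position para to the hydroxyl (C5') instead of ortho (C1'), because both positions are activated by the two oxygens. A stalled second migration and partial cleavage of the methyl ether on prolonged heating with the Lewis acid are lesser risks. Fallback, from 20 and returning at 24: magnesium-mediated ortho-formylation (MgCl2, Et3N, paraformaldehyde, MeCN, reflux; Casnati–Skattebøl conditions) delivers the formyl group inside a magnesium phenoxide chelate and cannot reach a para position. It should give 5-(4-formyl-3-hydroxyphenoxy)-2-hydroxy-4-methoxybenzaldehyde F4. Excess MeMgBr (THF, 0 °C) would convert this to the bis(1-hydroxyethyl) compound 2-(1-hydroxyethyl)-4-[3-hydroxy-4-(1-hydroxyethyl)phenoxy]-5-methoxyphenol F5, and benzylic oxidation with MnO2 (CH2Cl2, rt) would give 24.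

Step 11. The risks are stalling after one condensation, because the bis-phenoxide makes the methyl ketones less acidic, and base-induced oxa-Michael closure of the 2'-hydroxychalcone units to flavanones on the long reaction time a double condensation needs. Fallback, from 24 and returning at 28: both chelated hydroxyls are first protected (NaH, MOMCl, DMF), which should give 1-{5-[4-acetyl-3-(methoxymethoxy)phenoxy]-4-methoxy-2-(methoxymethoxy)phenyl}ethanone F6. Condensation of F6 with 25 (KOH, EtOH) would give the tetrakis-MOM bichalcone F7, which cannot cyclise. The conditions of step 12 would then remove all four acetals to give 28 directly.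

## Further compounds

F1 | step 8 | 1-[3-(benzyloxy)phenoxy]-2-methoxy-4-(methoxymethoxy)benzene | COCOc1ccc(Oc2cccc(OCc3ccccc3)c2)c(OC)c1
F2 | step 5 | {[2-methoxy-4-(methoxymethoxy)phenoxy]ethynyl}(trimethyl)silane | COCOc1ccc(OC#C[Si](C)(C)C)c(OC)c1
F3 | step 5 | 3-[2-methoxy-4-(methoxymethoxy)phenoxy]-2-(trimethylsilyl)phenol | COCOc1ccc(Oc2cccc(O)c2[Si](C)(C)C)c(OC)c1
F4 | step 10 | 5-(4-formyl-3-hydroxyphenoxy)-2-hydroxy-4-methoxybenzaldehyde | COc1cc(O)c(C=O)cc1Oc1ccc(C=O)c(O)c1
F5 | step 10 | 2-(1-hydroxyethyl)-4-[3-hydroxy-4-(1-hydroxyethyl)phenoxy]-5-methoxyphenol, mixture of diastereomers | COc1cc(O)c(C(C)O)cc1Oc1ccc(C(C)O)c(O)c1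
F6 | step 11 | 1-{5-[4-acetyl-3-(methoxymethoxy)phenoxy]-4-methoxy-2-(methoxymethoxy)phenyl}ethanone | COCOc1cc(OC)c(Oc2ccc(C(C)=O)c(OCOC)c2)cc1C(C)=O
F7 | step 11 | (2E)-1-[4-methoxy-2-(methoxymethoxy)-5-{3-(methoxymethoxy)-4-[(2E)-3-[4-(methoxymethoxy)phenyl]prop-2-enoyl]phenoxy}phenyl]-3-[4-(methoxymethoxy)phenyl]prop-2-en-1-one | COCOc1cc(OC)c(Oc2ccc(C(=O)/C=C/c3ccc(OCOC)cc3)c(OCOC)c2)cc1C(=O)/C=C/c1ccc(OCOC)cc1
A1 | alternative 1 | bis(methanesulfonate) of 28 at the two outer (4-hydroxyphenyl) oxygens | COc1cc(O)c(C(=O)/C=C/c2ccc(OS(C)(=O)=O)cc2)cc1Oc1ccc(C(=O)/C=C/c2ccc(OS(C)(=O)=O)cc2)c(O)c1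
A2 | alternative 1 | 3-{2-methoxy-4-[(2E)-3-{4-[(methylsulfonyl)oxy]phenyl}prop-2-enoyloxy]phenoxy}phenyl (2E)-3-{4-[(methylsulfonyl)oxy]phenyl}prop-2-enoate | COc1cc(OC(=O)/C=C/c2ccc(OS(C)(=O)=O)cc2)ccc1Oc1cccc(OC(=O)/C=C/c2ccc(OS(C)(=O)=O)cc2)c1
A3 | alternative 1 | (2E)-3-{4-[(methylsulfonyl)oxy]phenyl}prop-2-enoyl chloride | CS(=O)(=O)Oc1ccc(/C=C/C(=O)Cl)cc1
A4 | alternative 2 | tris-MOM ether of 28 (acetals on O2 and on both outer phenols, C2' hydroxyl free) | COc1cc(OCOC)c(C(=O)/C=C/c2ccc(OCOC)cc2)cc1Oc1ccc(C(=O)/C=C/c2ccc(OCOC)cc2)c(O)c1
A5 | alternative 2 | (2E)-1-[4-methoxy-2-(methoxymethoxy)-5-{[4-methoxy-4-(trimethylsilyloxy)buta-1,3-dien-2-yl]oxy}phenyl]-3-[4-(methoxymethoxy)phenyl]prop-2-en-1-one | C=C(Oc1cc(C(=O)/C=C/c2ccc(OCOC)cc2)c(OCOC)cc1OC)C=C(OC)O[Si](C)(C)C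
A6 | alternative 2 | (1E)-1-[4-(methoxymethoxy)phenyl]pent-1-en-4-yn-3-one | C#CC(=O)/C=C/c1ccc(OCOC)cc1
A7 | alternative 3 | 1-[5-(4-acetyl-3-hydroxyphenoxy)-2-hydroxy-4-methoxyphenyl]ethanone (identical with 24) | COc1cc(O)c(C(C)=O)cc1Oc1ccc(C(C)=O)c(O)c1
A8 | alternative 3 | 1-[3-(4-acetylphenoxy)-4-methoxyphenyl]ethanone | COc1ccc(C(C)=O)cc1Oc1ccc(C(C)=O)cc1
A9 | alternative 3 | 1-(3-hydroxy-4-methoxyphenyl)ethanone | COc1ccc(C(C)=O)cc1O
A10 | alternative 3 | 1-(4-fluorophenyl)ethanone | CC(=O)c1ccc(F)cc1
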